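Ring 1, ring 2 and ring 3 are the dihydrobenzofurans on arene A (bears the styryl group), arene B (central) and arene C (its ring carries the 3,5-dihydroxyphenyl group on C3); each is numbered O1, C2, C3, C3a, C4–C7a.
Cuts: the nine O–CH3 bonds of the permethyl ether; the three C3–aryl bonds (ring 3 C3–aryl, ring 2 C3–C4 of arene C, ring 1 C3–C4 of arene B), each traced to a C3 carboxyl plus an arylboronic acid; the C4–vinyl bond on arene A; last the C3–C3a bond of every ring, which leads back to a flavanone.
Enabling feature: ring 2 has a 2S carbon carrying 4-hydroxyphenyl, oxygen on C6 and a carbon substituent on C4, which is C2, 4'-O, 7-O and 5-O of (2S)-naringenin once its carbonyl carbon C4 is moved out of the pyranone onto C3 as a carboxyl; rings 1 and 3 show the same pattern in the 2R series.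
Ring formation: the 5-triflate of naringenin 7,4'-dimethyl ether is contracted by an oxidative 1,2-aryl shift (ring 2) and the triflate is borylated; a chromone triflate is arylated asymmetrically to the 2R flavanone, contracted the same way (rings 1 and 3, one common ester) and turned into the styryl acid (ring 1) or the boronic acid (ring 3).
Chain joining: ring 1, then ring 2, then ring 3, then the 3,5-dimethoxyphenyl group, by three nickel-catalysed decarboxylative arylations in which each C3 ester first rides along and is then hydrolysed and used as the radical precursor; ninefold demethylation ends the route.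
Stereochemistry: C2 of ring 2 from naringenin; C2 of rings 1 and 3 from the ligand-controlled 1,4-addition; every C3 is fixed trans to its C2 aryl group when the planar C3 radical is arylated (the C3 centre made in the contraction is only a relay); the E alkene comes in with the alkenylboronic acid.

Key step: step 3

Assumption: commercial (2S)-naringenin is taken to be of high enantiomeric purity (to be checked by chiral HPLC on 3, the mirror image of 11), and (S)-t-BuPyOx is taken to give the 2R flavanone as its cyclic-enone model predicts; otherwise the (R)-ligand is used.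

Step 1
Reactants: 1 (2S)-naringenin
Product: 2 (2S)-5-hydroxy-7-methoxy-2-(4-methoxyphenyl)chroman-4-one
Conditions: MeOH (2.2 equiv), PPh3, DIAD, THF, 0 °C to rt
Reagents that add atoms: methanol, CO
Why: Mitsunobu etherification methylates the two free phenols (7-OH, then 4'-OH) but not the 5-OH that is hydrogen-bonded to C4=O, and since no free base is present the C2 centre should not be scrambled by opening to the chalcone or the quinone methide.

Step 2
Reactants: 2 (2S)-5-hydroxy-7-methoxy-2-(4-methoxyphenyl)chroman-4-one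
Product: 3 (2S)-7-methoxy-2-(4-methoxyphenyl)-4-oxochroman-5-yl trifluoromethanesulfonate
Conditions: Tf2O, pyridine, CH2Cl2, 0 °C
Reagents that add atoms: trifluoromethanesulfonic anhydride (Tf2O), O=S(=O)(OS(=O)(=O)C(F)(F)F)C(F)(F)F
Why: Aryl triflate formation at the remaining chelated phenol with Tf2O and a weak amine base turns the naringenin 5-oxygen directly into the later cross-coupling handle and lowers the electron density of the arene enough to shield it from the oxidant of step 3, without enolising C3.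

Step 3
Reactants: 3 (2S)-7-methoxy-2-(4-methoxyphenyl)-4-oxochroman-5-yl trifluoromethanesulfonate
Product: 5 methyl (2S,3S)-6-methoxy-2-(4-methoxyphenyl)-4-(trifluoromethylsulfonyloxy)-2,3-dihydro-1-benzofuran-3-carboxylate, via methyl enol ether 4 (not isolated)
Conditions: HC(OMe)3, H2SO4, rt; then PhI(OAc)2 (1.1 equiv), rt
Reagents that add atoms: trimethyl orthoformate, COC(OC)OC
Why: Acid and orthoformate convert the C4 ketone of 3 into methyl enol ether 4, PhI(OAc)2 (trivalent iodine) attacks C3 anti to the equatorial C2 aryl group, methanol adds to C4, and the two ketal oxygens then push the fused aryl carbon C4a from C4 to C3 with loss of PhI, the dimethoxycarbenium ion collapsing to the methyl ester. The closest known reaction type is the oxidative 1,2-aryl-shift ring contraction of flavanones to trans-2-aryl-2,3-dihydrobenzofuran-3-carboxylates by trivalent iodine or trivalent thallium reagents in trimethyl orthoformate. Ring 2 is not closed by a cyclisation: it arises by contraction of the six-membered pyranone, the new ring bond C3–C3a being made in a suprafacial 1,2-shift of semipinacol type that leaves the old C4 outside the ring as the ester carbon. The new C3 centre is controlled by C2, because the iodane sits trans-diequatorial to the aryl group and migration inverts C3, which gives the trans ester (also the thermodynamic epimer) while C2 itself is untouched. The step needs the fused-aryl shift to beat migration of the C2 aryl group (isoflavone) and dehydrogenation (flavone): the equatorial C3–iodine bond is antiperiplanar to C4–C4a but not to the C2–aryl bond, and C4a stays activated by the ortho ring oxygen and the para 7-methoxy group despite the triflate, which in turn keeps the product arene from reacting with excess oxidant.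

Step 4
Reactants: 5 methyl (2S,3S)-6-methoxy-2-(4-methoxyphenyl)-4-(trifluoromethylsulfonyloxy)-2,3-dihydro-1-benzofuran-3-carboxylate
Product: 6 [(2S,3S)-6-methoxy-3-(methoxycarbonyl)-2-(4-methoxyphenyl)-2,3-dihydro-1-benzofuran-4-yl]boronic acid
Conditions: B2(OH)4, Pd(OAc)2 (cat.), XPhos, KOAc, MeOH, 60 °C
Reagents that add atoms: tetrahydroxydiboron, OB(O)B(O)O
Why: Palladium-catalysed Miyaura borylation of the aryl triflate with tetrahydroxydiboron should give the free boronic acid directly, the weak acetate base leaving the C3 ester and both stereocentres untouched.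

Step 5
Reactants: 7 5,7-dihydroxy-4H-chromen-4-one
Product: 8 5-hydroxy-7-methoxy-4H-chromen-4-one
Conditions: MeI (1.1 equiv), K2CO3, acetone, reflux
Reagents that add atoms: iodomethane, CI
Why: Williamson etherification with one equivalent of MeI is selective for the more acidic 7-OH because the 5-OH is tied up in a hydrogen bond to the pyranone carbonyl.

Step 6
Reactants: 8 5-hydroxy-7-methoxy-4H-chromen-4-one
Product: 9 7-methoxy-4-oxo-4H-chromen-5-yl trifluoromethanesulfonate
Conditions: Tf2O, pyridine, CH2Cl2, 0 °C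
Reagents that add atoms: trifluoromethanesulfonic anhydride (Tf2O), O=S(=O)(OS(=O)(=O)C(F)(F)F)C(F)(F)F
Why: Aryl triflate formation as in step 2, the sulfonate also making the chromone a better conjugate acceptor for step 7.

Step 7
Reactants: 9 7-methoxy-4-oxo-4H-chromen-5-yl trifluoromethanesulfonate; 10 4-methoxyphenylboronic acid
Product: 11 (2R)-7-methoxy-2-(4-methoxyphenyl)-4-oxochroman-5-yl trifluoromethanesulfonate
Conditions: Pd(OCOCF3)2 (5 mol %), (S)-t-BuPyOx (6 mol %), NH4PF6, H2O, ClCH2CH2Cl, 60 °C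
Reagents that add atoms: none
Why: Palladium-catalysed asymmetric conjugate addition of an arylboronic acid to a chromone (insertion of C2=C3 into an aryl–palladium bond, then protonolysis of the palladium enolate) creates C2 under control of the (S)-t-BuPyOx ligand, which should expose the face leading to the 2R flavanone, and the cationic divalent palladium catalyst does not insert into the aryl triflate.

Step 8
Reactants: 11 (2R)-7-methoxy-2-(4-methoxyphenyl)-4-oxochroman-5-yl trifluoromethanesulfonate
Product: 13 methyl (2R,3R)-6-methoxy-2-(4-methoxyphenyl)-4-(trifluoromethylsulfonyloxy)-2,3-dihydro-1-benzofuran-3-carboxylate, via methyl enol ether 12 (not isolated)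
Conditions: HC(OMe)3, H2SO4, rt; then PhI(OAc)2 (1.1 equiv), rt
Reagents that add atoms: trimethyl orthoformate, COC(OC)OC
Why: Same oxidative 1,2-aryl-shift ring contraction as in step 3 on the enantiomeric flavanone, the 2R centre again placing the C3 ester trans.

Step 9
Reactants: 13 methyl (2R,3R)-6-methoxy-2-(4-methoxyphenyl)-4-(trifluoromethylsulfonyloxy)-2,3-dihydro-1-benzofuran-3-carboxylate; 14 (E)-2-(4-methoxyphenyl)ethenylboronic acid
Product: 15 methyl (2R,3R)-6-methoxy-2-(4-methoxyphenyl)-4-[(E)-2-(4-methoxyphenyl)ethenyl]-2,3-dihydro-1-benzofuran-3-carboxylate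
Conditions: Pd(OAc)2 (cat.), SPhos, K3PO4, toluene/H2O, 80 °C
Reagents that add atoms: none
Why: Suzuki–Miyaura coupling of the aryl triflate with the E-alkenylboronic acid should proceed with retention of the alkene geometry, the bulky biarylphosphine supporting oxidative addition at the ortho-substituted C4 carbon.

Step 10
Reactants: 15 methyl (2R,3R)-6-methoxy-2-(4-methoxyphenyl)-4-[(E)-2-(4-methoxyphenyl)ethenyl]-2,3-dihydro-1-benzofuran-3-carboxylate
Product: 16 (2R,3R)-6-methoxy-2-(4-methoxyphenyl)-4-[(E)-2-(4-methoxyphenyl)ethenyl]-2,3-dihydro-1-benzofuran-3-carboxylic acid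
Conditions: LiOH·H2O, THF/MeOH/H2O, rt; then 1 M HCl, 0 °C
Reagents that add atoms: lithium hydroxide, [Li+].[OH-]
Why: Saponification of the methyl ester; C2 is safe because expulsion of the ring oxygen from the C3 enolate would be the reverse of a 5-endo-trig closure, and any epimerisation at C3 is immaterial since C3 becomes a radical in step 12.

Step 11
Reactants: 13 methyl (2R,3R)-6-methoxy-2-(4-methoxyphenyl)-4-(trifluoromethylsulfonyloxy)-2,3-dihydro-1-benzofuran-3-carboxylate
Product: 17 [(2R,3R)-6-methoxy-3-(methoxycarbonyl)-2-(4-methoxyphenyl)-2,3-dihydro-1-benzofuran-4-yl]boronic acid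
Conditions: B2(OH)4, Pd(OAc)2 (cat.), XPhos, KOAc, MeOH, 60 °C
Reagents that add atoms: tetrahydroxydiboron, OB(O)B(O)O
Why: Miyaura borylation as in step 4 on the enantiomeric triflate.

Step 12
Reactants: 16 ring 1 styryl acid; 6 ring 2 boronic acid
Product: 19 ring 1–ring 2 methyl ester (C3 of ring 1 bonded to C4 of arene B), via TCNHPI ester 18 (not isolated)
Conditions: TCNHPI, DIC, DMAP (cat.), CH2Cl2, rt; filtration, solvent exchange; then 6, NiCl2·6H2O (20 mol %), bathophenanthroline, Et3N, 1,4-dioxane/DMF, 75 °C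
Reagents that add atoms: N-hydroxytetrachlorophthalimide (TCNHPI), O=C1N(O)C(=O)c2c(Cl)c(Cl)c(Cl)c(Cl)c12 (its atoms stay in 18 only and are lost again before 19)
Why: Nickel-catalysed decarboxylative Suzuki-type arylation of a redox-active ester: electron transfer to 18 and loss of CO2 give the planar benzylic C3 radical of ring 1, and the aryl–nickel species formed from 6 should deliver arene B to the face opposite the C2 aryl group, setting C3 (R) trans.

Step 13
Reactants: 19 ring 1–ring 2 methyl ester
Product: 20 ring 1–ring 2 carboxylic acid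
Conditions: LiOH·H2O, THF/MeOH/H2O, 40 °C; then 1 M HCl, 0 °C
Reagents that add atoms: lithium hydroxide, [Li+].[OH-]
Why: Saponification as in step 10 (the more hindered ester needs gentle warming), again without risk to the C2 centres.

Step 14
Reactants: 20 ring 1–ring 2 carboxylic acid; 17 ring 3 boronic acid
Product: 22 ring 1–ring 2–ring 3 methyl ester (C3 of ring 2 bonded to C4 of arene C), via TCNHPI ester 21 (not isolated)
Conditions: TCNHPI, DIC, DMAP (cat.), CH2Cl2, rt; filtration, solvent exchange; then 17, NiCl2·6H2O (20 mol %), bathophenanthroline, Et3N, 1,4-dioxane/DMF, 75 °C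
Reagents that add atoms: N-hydroxytetrachlorophthalimide (TCNHPI), O=C1N(O)C(=O)c2c(Cl)c(Cl)c(Cl)c(Cl)c12 (its atoms stay in 21 only and are lost again before 22)
Why: Second nickel-catalysed decarboxylative arylation of a redox-active ester, the C3 radical of ring 2 being arylated by 17 anti to its C2 aryl group so that C3 (S) becomes trans and C4 of arene C is attached.

Step 15
Reactants: 22 ring 1–ring 2–ring 3 methyl ester
Product: 23 ring 1–ring 2–ring 3 carboxylic acid
Conditions: LiOH·H2O, THF/MeOH/H2O, 40 °C; then 1 M HCl, 0 °C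
Reagents that add atoms: lithium hydroxide, [Li+].[OH-]
Why: Saponification as in step 13.

Step 16
Reactants: 23 ring 1–ring 2–ring 3 carboxylic acid; 24 3,5-dimethoxyphenylboronic acid
Product: 26 nona-O-methylmiyabenol A, via TCNHPI ester 25 (not isolated)
Conditions: TCNHPI, DIC, DMAP (cat.), CH2Cl2, rt; filtration, solvent exchange; then 24, NiCl2·6H2O (20 mol %), bathophenanthroline, Et3N, 1,4-dioxane/DMF, 75 °C
Reagents that add atoms: N-hydroxytetrachlorophthalimide (TCNHPI), O=C1N(O)C(=O)c2c(Cl)c(Cl)c(Cl)c(Cl)c12 (its atoms stay in 25 only and are lost again before 26)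
Why: Third nickel-catalysed decarboxylative arylation of a redox-active ester, here with an unhindered boronic acid, should place the 3,5-dimethoxyphenyl group on C3 of ring 3 trans to the C2 aryl group (3R).

Step 17
Reactants: 26 nona-O-methylmiyabenol A
Product: 27 miyabenol A
Conditions: BCl3, n-Bu4NI, CH2Cl2, −78 to 0 °C; then MeOH and pH 7 buffer at −78 °C
Reagents that add atoms: none
Why: Lewis-acid ether cleavage assisted by iodide (BCl3 complexes each aryl methyl ether and iodide removes the methyl group by SN2) runs at low temperature without protic acid until the cold buffered quench, which should spare the three para-oxygenated benzylic C2–O bonds and keep the stilbene from cyclising onto arene B.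

Compound list
1 | (2S)-naringenin, (2S)-5,7-dihydroxy-2-(4-hydroxyphenyl)chroman-4-one | O=C1C[C@@H](c2ccc(O)cc2)Oc2cc(O)cc(O)c21 | starting material
2 | (2S)-5-hydroxy-7-methoxy-2-(4-methoxyphenyl)chroman-4-one (7,4'-di-O-methylnaringenin) | O=C1C[C@@H](c2ccc(OC)cc2)Oc2cc(OC)cc(O)c21 | intermediate
3 | (2S)-7-methoxy-2-(4-methoxyphenyl)-4-oxochroman-5-yl trifluoromethanesulfonate | O=C1C[C@@H](c2ccc(OC)cc2)Oc2cc(OC)cc(OS(=O)(=O)C(F)(F)F)c21 | intermediate
4 | (2S)-4,7-dimethoxy-2-(4-methoxyphenyl)-2H-chromen-5-yl trifluoromethanesulfonate (methyl enol ether of 3) | COC1=C[C@@H](c2ccc(OC)cc2)Oc2cc(OC)cc(OS(=O)(=O)C(F)(F)F)c21 | intermediate (not isolated)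
5 | methyl (2S,3S)-6-methoxy-2-(4-methoxyphenyl)-4-(trifluoromethylsulfonyloxy)-2,3-dihydro-1-benzofuran-3-carboxylate (trans) | FC(F)(F)S(=O)(=O)Oc1cc(OC)cc2c1[C@H](C(=O)OC)[C@@H](c1ccc(OC)cc1)O2 | intermediate
6 | [(2S,3S)-6-methoxy-3-(methoxycarbonyl)-2-(4-methoxyphenyl)-2,3-dihydro-1-benzofuran-4-yl]boronic acid | OB(O)c1cc(OC)cc2c1[C@H](C(=O)OC)[C@@H](c1ccc(OC)cc1)O2 | intermediate
7 | 5,7-dihydroxy-4H-chromen-4-one | O=c1ccoc2cc(O)cc(O)c12 | starting material
8 | 5-hydroxy-7-methoxy-4H-chromen-4-one | O=c1ccoc2cc(OC)cc(O)c12 | intermediate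
9 | 7-methoxy-4-oxo-4H-chromen-5-yl trifluoromethanesulfonate | O=c1ccoc2cc(OC)cc(OS(=O)(=O)C(F)(F)F)c12 | intermediate
10 | 4-methoxyphenylboronic acid | COc1ccc(B(O)O)cc1 | starting material
11 | (2R)-7-methoxy-2-(4-methoxyphenyl)-4-oxochroman-5-yl trifluoromethanesulfonate | O=C1C[C@H](c2ccc(OC)cc2)Oc2cc(OC)cc(OS(=O)(=O)C(F)(F)F)c21 | intermediate
12 | (2R)-4,7-dimethoxy-2-(4-methoxyphenyl)-2H-chromen-5-yl trifluoromethanesulfonate (methyl enol ether of 11) | COC1=C[C@H](c2ccc(OC)cc2)Oc2cc(OC)cc(OS(=O)(=O)C(F)(F)F)c21 | intermediate (not isolated)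
13 | methyl (2R,3R)-6-methoxy-2-(4-methoxyphenyl)-4-(trifluoromethylsulfonyloxy)-2,3-dihydro-1-benzofuran-3-carboxylate (trans) | FC(F)(F)S(=O)(=O)Oc1cc(OC)cc2c1[C@@H](C(=O)OC)[C@H](c1ccc(OC)cc1)O2 | intermediate
14 | (E)-2-(4-methoxyphenyl)ethenylboronic acid | COc1ccc(/C=C/B(O)O)cc1 | starting material
15 | methyl (2R,3R)-6-methoxy-2-(4-methoxyphenyl)-4-[(E)-2-(4-methoxyphenyl)ethenyl]-2,3-dihydro-1-benzofuran-3-carboxylate | COc1ccc(/C=C/c2cc(OC)cc3c2[C@@H](C(=O)OC)[C@H](c2ccc(OC)cc2)O3)cc1 | intermediate
16 | (2R,3R)-6-methoxy-2-(4-methoxyphenyl)-4-[(E)-2-(4-methoxyphenyl)ethenyl]-2,3-dihydro-1-benzofuran-3-carboxylic acid | COc1ccc(/C=C/c2cc(OC)cc3c2[C@@H](C(=O)O)[C@H](c2ccc(OC)cc2)O3)cc1 | intermediate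
17 | [(2R,3R)-6-methoxy-3-(methoxycarbonyl)-2-(4-methoxyphenyl)-2,3-dihydro-1-benzofuran-4-yl]boronic acid | OB(O)c1cc(OC)cc2c1[C@@H](C(=O)OC)[C@H](c1ccc(OC)cc1)O2 | intermediate
18 | 4,5,6,7-tetrachloro-1,3-dioxoisoindolin-2-yl ester of 16 | COc1ccc(/C=C/c2cc(OC)cc3c2[C@@H](C(=O)ON2C(=O)c4c(Cl)c(Cl)c(Cl)c(Cl)c4C2=O)[C@H](c2ccc(OC)cc2)O3)cc1 | intermediate (not isolated)
19 | methyl (2S,3S)-6-methoxy-2-(4-methoxyphenyl)-4-{(2R,3R)-6-methoxy-2-(4-methoxyphenyl)-4-[(E)-2-(4-methoxyphenyl)ethenyl]-2,3-dihydro-1-benzofuran-3-yl}-2,3-dihydro-1-benzofuran-3-carboxylate | COc1ccc(/C=C/c2cc(OC)cc3c2[C@@H](c2cc(OC)cc4c2[C@H](C(=O)OC)[C@@H](c2ccc(OC)cc2)O4)[C@H](c2ccc(OC)cc2)O3)cc1 | intermediate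
20 | carboxylic acid of 19 (CO2H on C3 of ring 2; ring 1 2R,3R; ring 2 2S,3S) | COc1ccc(/C=C/c2cc(OC)cc3c2[C@@H](c2cc(OC)cc4c2[C@H](C(=O)O)[C@@H](c2ccc(OC)cc2)O4)[C@H](c2ccc(OC)cc2)O3)cc1 | intermediate
21 | 4,5,6,7-tetrachloro-1,3-dioxoisoindolin-2-yl ester of 20 | COc1ccc(/C=C/c2cc(OC)cc3c2[C@@H](c2cc(OC)cc4c2[C@H](C(=O)ON2C(=O)c5c(Cl)c(Cl)c(Cl)c(Cl)c5C2=O)[C@@H](c2ccc(OC)cc2)O4)[C@H](c2ccc(OC)cc2)O3)cc1 | intermediate (not isolated)
22 | methyl (2R,3R)-6-methoxy-2-(4-methoxyphenyl)-4-[(2S,3S)-6-methoxy-2-(4-methoxyphenyl)-4-{(2R,3R)-6-methoxy-2-(4-methoxyphenyl)-4-[(E)-2-(4-methoxyphenyl)ethenyl]-2,3-dihydro-1-benzofuran-3-yl}-2,3-dihydro-1-benzofuran-3-yl]-2,3-dihydro-1-benzofuran-3-carboxylate | COc1ccc(/C=C/c2cc(OC)cc3c2[C@@H](c2cc(OC)cc4c2[C@H](c2cc(OC)cc5c2[C@@H](C(=O)OC)[C@H](c2ccc(OC)cc2)O5)[C@@H](c2ccc(OC)cc2)O4)[C@H](c2ccc(OC)cc2)O3)cc1 | intermediate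
23 | carboxylic acid of 22 (CO2H on C3 of ring 3; ring 1 2R,3R; ring 2 2S,3S; ring 3 2R,3R) | COc1ccc(/C=C/c2cc(OC)cc3c2[C@@H](c2cc(OC)cc4c2[C@H](c2cc(OC)cc5c2[C@@H](C(=O)O)[C@H](c2ccc(OC)cc2)O5)[C@@H](c2ccc(OC)cc2)O4)[C@H](c2ccc(OC)cc2)O3)cc1 | intermediate
24 | 3,5-dimethoxyphenylboronic acid | COc1cc(OC)cc(B(O)O)c1 | starting material
25 | 4,5,6,7-tetrachloro-1,3-dioxoisoindolin-2-yl ester of 23 | COc1ccc(/C=C/c2cc(OC)cc3c2[C@@H](c2cc(OC)cc4c2[C@H](c2cc(OC)cc5c2[C@@H](C(=O)ON2C(=O)c6c(Cl)c(Cl)c(Cl)c(Cl)c6C2=O)[C@H](c2ccc(OC)cc2)O5)[C@@H](c2ccc(OC)cc2)O4)[C@H](c2ccc(OC)cc2)O3)cc1 | intermediate (not isolated)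
26 | nona-O-methylmiyabenol A (all nine phenols as methyl ethers; ring 1 2R,3R; ring 2 2S,3S; ring 3 2R,3R; E alkene) | COc1ccc(/C=C/c2cc(OC)cc3c2[C@@H](c2cc(OC)cc4c2[C@H](c2cc(OC)cc5c2[C@@H](c2cc(OC)cc(OC)c2)[C@H](c2ccc(OC)cc2)O5)[C@@H](c2ccc(OC)cc2)O4)[C@H](c2ccc(OC)cc2)O3)cc1 | intermediate
27 | miyabenol A (ring 1 2R,3R; ring 2 2S,3S; ring 3 2R,3R; E alkene) | Oc1ccc(/C=C/c2cc(O)cc3c2[C@@H](c2cc(O)cc4c2[C@H](c2cc(O)cc5c2[C@@H](c2cc(O)cc(O)c2)[C@H](c2ccc(O)cc2)O5)[C@@H](c2ccc(O)cc2)O4)[C@H](c2ccc(O)cc2)O3)cc1 | target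

Total step count: 17.
Longest linear sequence: 12 steps (steps 5 to 10 and 12 to 17, from 7). The naringenin branch reaches the target in 10 steps.

Steps most likely to fail

Risk 1, step 14 (the most congested bond; step 12 is the same reaction on smaller partners). The benzylic C3 radical of ring 2 is flanked by the C2 aryl group and by all of ring 1 on C4. Its capture by the aryl–nickel species from the ortho-substituted boronic acid 17 may be slower than hydrogen abstraction or dimerisation of the radical, than protodeboronation of 17, and than base-induced ketene formation from the α-aryl active ester 21. The fallback makes the aryl partner an electrophile and drops the active ester; it sets out from 13 and 20 and returns to the route at 22. Ruthenium-catalysed triflate–bromide exchange on 13 ([Cp*Ru(MeCN)3]OTf, LiBr, DMI, 100 °C) gives methyl (2R,3R)-4-bromo-6-methoxy-2-(4-methoxyphenyl)-2,3-dihydro-1-benzofuran-3-carboxylate F1. Free acid 20 and F1 are then joined by metallaphotoredox decarboxylative arylation (Ir[dF(CF3)ppy]2(dtbbpy)PF6, NiCl2·glyme, dtbbpy, Cs2CO3, DMF, blue light, rt), in which oxidative addition of the bromide to zerovalent nickel replaces the slow boron-to-nickel transfer. The carboxylate is oxidised directly to the same C3 radical, so the trans preference is unchanged.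

Risk 2, step 12. Transmetalation of the hindered, ester-flanked boronic acid 6 may be too slow under the amine-base conditions at 75 °C, so that the ring 1 radical is reduced or dimerises and 6 is protodeboronated. The fallback is a reductive cross-electrophile coupling that needs neither boron nor base; it sets out from 5 and 16 and returns at 19. Triflate 5 is converted ([Cp*Ru(MeCN)3]OTf, NaI, DMI, 100 °C) into methyl (2S,3S)-4-iodo-6-methoxy-2-(4-methoxyphenyl)-2,3-dihydro-1-benzofuran-3-carboxylate F2. Acid 16 is converted (N-hydroxyphthalimide, DIC, DMAP, CH2Cl2) into the isolated 1,3-dioxoisoindolin-2-yl (2R,3R)-6-methoxy-2-(4-methoxyphenyl)-4-[(E)-2-(4-methoxyphenyl)ethenyl]-2,3-dihydro-1-benzofuran-3-carboxylate F3. F2 and F3 are coupled with NiBr2·glyme, dtbbpy and Zn in DMA at rt, the aryl–nickel iodide capturing the C3 radical anti to the C2 aryl group to give 19.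

Risk 3, step 3. With the triflate on the migrating arene the 1,2-shift may become slow enough for loss of the C2 proton (flavone) or migration of the electron-rich C2 anisyl group (isoflavone) to take over. The fallback forms the same C3–C3a bond by a Wolff rearrangement, whose carbene pathway does not depend on the electron density of the migrating arene; it sets out from 3 and returns at 5. Enolisation and trifluoroacetylation of 3 (LiN(SiMe3)2, CF3CO2CH2CF3, THF, −78 °C) give (2S)-7-methoxy-2-(4-methoxyphenyl)-4-oxo-3-(trifluoroacetyl)chroman-5-yl trifluoromethanesulfonate F4. Detrifluoroacetylative diazo transfer (MsN3, Et3N, H2O, MeCN, rt) gives (2R)-3-diazo-7-methoxy-2-(4-methoxyphenyl)-4-oxochroman-5-yl trifluoromethanesulfonate F5, which has the same spatial arrangement at C2 as 3 (only the descriptor changes). Irradiation of F5 in methanol (365 nm) moves C4a from the carbonyl carbon to the carbene carbon C3, and methanol traps the ring-contracted ketene as 5 together with its cis epimer, methyl (2S,3R)-6-methoxy-2-(4-methoxyphenyl)-4-(trifluoromethylsulfonyloxy)-2,3-dihydro-1-benzofuran-3-carboxylate F6. Catalytic DBU in methanol equilibrates F6 to the trans ester 5.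

Further compounds
F1 | step 14 | methyl (2R,3R)-4-bromo-6-methoxy-2-(4-methoxyphenyl)-2,3-dihydro-1-benzofuran-3-carboxylate | Brc1cc(OC)cc2c1[C@@H](C(=O)OC)[C@H](c1ccc(OC)cc1)O2
F2 | step 12 | methyl (2S,3S)-4-iodo-6-methoxy-2-(4-methoxyphenyl)-2,3-dihydro-1-benzofuran-3-carboxylate | Ic1cc(OC)cc2c1[C@H](C(=O)OC)[C@@H](c1ccc(OC)cc1)O2
F3 | step 12 | 1,3-dioxoisoindolin-2-yl (2R,3R)-6-methoxy-2-(4-methoxyphenyl)-4-[(E)-2-(4-methoxyphenyl)ethenyl]-2,3-dihydro-1-benzofuran-3-carboxylate | COc1ccc(/C=C/c2cc(OC)cc3c2[C@@H](C(=O)ON2C(=O)c4ccccc4C2=O)[C@H](c2ccc(OC)cc2)O3)cc1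
F4 | step 3 | (2S)-7-methoxy-2-(4-methoxyphenyl)-4-oxo-3-(trifluoroacetyl)chroman-5-yl trifluoromethanesulfonate (C3 epimers and enol form) | O=C1C(C(=O)C(F)(F)F)[C@@H](c2ccc(OC)cc2)Oc2cc(OC)cc(OS(=O)(=O)C(F)(F)F)c21
F5 | step 3 | (2R)-3-diazo-7-methoxy-2-(4-methoxyphenyl)-4-oxochroman-5-yl trifluoromethanesulfonate | O=C1C(=[N+]=[N-])[C@@H](c2ccc(OC)cc2)Oc2cc(OC)cc(OS(=O)(=O)C(F)(F)F)c21
F6 | step 3 | methyl (2S,3R)-6-methoxy-2-(4-methoxyphenyl)-4-(trifluoromethylsulfonyloxy)-2,3-dihydro-1-benzofuran-3-carboxylate (cis) | FC(F)(F)S(=O)(=O)Oc1cc(OC)cc2c1[C@@H](C(=O)OC)[C@@H](c1ccc(OC)cc1)O2
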